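A small charge of protic impurity, 0.0680 M against 0.34 M of starting complex, gave me the line to watch. I supposed that each protic impurity quenches one starting complex, which makes it the limiting reagent of that side reaction. With h and m the charges of protic impurity and starting complex, and b the share of the charged complex held as complex with two exchanged, the balance gives

L = (1 − h/m − b)/2, which at b = 0 is 40.0%.

I called L the crossing level, the share of complex with one exchanged above which it holds more than starting complex, once the impurity has reacted. Any complex with two exchanged lowers L.

| flask | starting complex | incoming ligand | leaving ligand | protic impurity | remark | time |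
|---|---|---|---|---|---|---|
| green | 0.34 M | 0.27 M | 1.7 M | 0.068 M | run made earlier |  |
| red | 0.34 M | 0.58 M | 1.7 M | 0.068 M | run made earlier |  |
| teal | 0.34 M | 1.5 M | 1.7 M | 0.068 M | run made earlier |  |
| north | 0.34 M | 0.272 M | 1.70 M | 0.0680 M |  | 12 h |
| south-west | 0.34 M | 0.408 M | 1.70 M | 0.0680 M |  | 12 h |
| south | 0.34 M | 1.36 M | 1.70 M | 0.0680 M |  | 12 h |

- green (time / h: complex with one exchanged / %): 1.50: 4.2; 3.00: 5.3; 5.00: 10.2; 6.00: 10.0; 8.00: 14.4
- red (time / h: complex with one exchanged / %): 0.667: 5.4; 1.33: 9.9; 2.50: 12.8; 4.00: 17.5; 8.00: 25.3
- teal (time / h: complex with one exchanged / %): 0.667: 13.6; 1.33: 19.8; 2.50: 26.9; 4.00: 31.6; 8.00: 38.8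

(scatter of a reading: 1 percentage point)

- which of these holds the largest part of the starting complex at the end of north (complex with one exchanged / complex with two exchanged / starting complex)
- which of these holds the largest part of the starting complex at the end of south-west (complex with one exchanged / complex with two exchanged / starting complex)
- which of these holds the largest part of the starting complex at the end of south (complex with one exchanged / complex with two exchanged / starting complex)
- amount of complex with one exchanged at the end of south, in percent of the starting complex charged

I needed south's complex with one exchanged at its end, and I reckoned it two ways. The first teal and red readings, divided by their time and by the charge of incoming ligand X, gave 3.78 × 10⁻⁵ L mol⁻¹ s⁻¹ and 3.88 × 10⁻⁵ L mol⁻¹ s⁻¹. So I read the rise as going with X·t, with k the teal value. My first way was a simple clock: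

(1 − h/m)(1 − exp(−k·X·t)) = 71.3%

My second way scaled south onto teal, where it falls at 10.9 h, and continued teal's gain per doubling of time:

42.0%

The two parted, so I tried the clock on teal's last reading. It gave 64.3% where 38.8% was read, so the clock was the one that cheated. I kept the second value, which stands above L even at b = 0, and I expected complex with one exchanged to lead in south. North and south-west scale to before teal's 31.6% at 4.00 h, below L, so I expected starting complex to lead there.

The forecast answered starting complex, starting complex and starting complex for north, south-west and south, with 42% for the amount asked. On south's starting complex its words were: “stays largest, though narrowly”. There we parted.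

    starting complex + incoming ligand ⇌ leaving ligand + complex with one exchanged (K = 0.660, k = 5.30 × 10⁻⁵ L mol⁻¹ s⁻¹)
    complex with one exchanged + incoming ligand ⇌ leaving ligand + complex with two exchanged (K = 12.0, k = 1.30 × 10⁻⁵ L mol⁻¹ s⁻¹)
    protic impurity + starting complex → quenched substrate (k = 7.00 × 10⁻⁴ L mol⁻¹ s⁻¹)
    crystals ⇌ complex with one exchanged, rate k4*(cs4 - [complex with one exchanged]) while solid is left; crystals form when [complex with one exchanged] > cs4 (solubility = 0.230 M, k = 0.00100 s⁻¹)
    leaving ligand → by-product carried off (k = 6.40 × 10⁻⁵ s⁻¹)

North and south-west stayed with starting complex, but south gave complex with one exchanged as the largest: 39.5%, against 20.2% of starting complex and 20.6% of complex with two exchanged. With that b, L stood at 29.7%, and the reading lay above it. South had not come to rest: at 120 h complex with one exchanged stood at 0.952% and complex with two exchanged at 79.1%.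

The neighbouring flask is south with 0.017 M of protic impurity, where L at b = 0 is 47.5%. That flask gave 46.4% of complex with one exchanged against 26% of starting complex, and this amount lay above the 36.0% to which its 23.0% of complex with two exchanged puts L.

The earlier runs and the new flask come from a simulation from invented constants, and the scatter is random.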